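Set the 1.0% of trapped intermediate in the north-west run beside its 38.1% of product at 120 s: that reading is twice the scatter of 0.5 percentage points, so read no ratio from one point.

in all of them: substrate 10 mM
- north-west: partner 40 mM; capture agent 1 mM; run made earlier
- flask: partner 40.0 mM; capture agent 0.500 mM; time 6.0 min

north-west run (percent of the substrate charged)

| time / s | trapped intermediate / % | product / % |
|---|---|---|
| 20.0 | 0.5 | 5.9 |
| 40.0 | 0 | 14.3 |
| 60.0 | 0.3 | 21.4 |
| 80.0 | 0.8 | 28.9 |
| 120 | 1.0 | 38.1 |

(scatter of a reading: 0.5 percentage points)

* ratio of trapped intermediate to product at 15 s
* ratio of trapped intermediate to product at 1.0 min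
* ratio of trapped intermediate to product at 6.0 min

- no earlier run changes the charge of capture agent; that part of a forecast is a guess

Divide trapped intermediate by product and by c(capture agent), then work this out from two separate sets of north-west readings. The first 3 readings, summed, give 0.0192 /mM, with an uncertainty of 0.0208 /mM. The last 2 give 0.0269 /mM, with 0.0106 /mM. They part by 0.00763 /mM, less than the 0.0233 /mM that scatter puts on that gap, so these readings neither show a drift nor exclude one. The early figure is the less precise of the two, since its uncertainty is larger than that of the late figure.

Pool the 5 readings into the trap selectivity, the summed trapped intermediate over the summed product per mM of capture agent: 0.0239 /mM. Taking trapping as first order in capture agent, which is my guess, I reckon 0.0120 for this flask at 1.0 min. The time 15 s lies earlier than the first reading, and 6.0 min is 3.00 times the last, so I hold the same figure there with less trust.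

The forecast gives 0.012, 0.012 and 0.011, and says: “This order is a guess, as is the constant ratio”. It matches my figure at 1.0 min, from the same readings, and goes lower at 6.0 min, where I stay.

The flask gives 0.00657, 0.0107 and 0.0217.

    substrate ⇌ intermediate A (K = 1.10, k = 0.0486 /s)
    capture agent + intermediate B → trapped intermediate (k = 0.468 /M/s)
    substrate + partner ⇌ intermediate B (K = 38.0 /M, k = 0.346 /M/s)
    intermediate A → product (k = 0.0126 /s)

Per mM of capture agent, this flask gives 0.0131 /mM at 15 s, 0.0215 /mM at 1.0 min, near the trap selectivity of 0.0239 /mM, and 0.0434 /mM at 6.0 min. The rate of trapping over the rate of product formation is 0.0115 at 0.600 min, with intermediate B at 20.8% and intermediate A at 32.8%, and 0.0296 at 6.00 min, with 15.1% and 6.61%. The neighbour flask charged with 2.0 mM of capture agent gives 0.0839 at 6.00 min, which divided by that charge is 0.0420 /mM.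

The data stem from a simulated flask on assumed constants.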